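Each inner furan is 2,4-disubstituted, with C5 unsubstituted and a (CH2)3 chain on C4, so it is cut across C3–C4: O1–C5–C4 becomes a 2-alkylacrylate ester and C2–C3 a vinyl carbinol. One double ring-closing metathesis of an acyclic tetraene bis-acrylate forms both C3=C4 bonds and both five-membered lactone rings at once; hydride reduction and dehydration then aromatise the bis-butenolide to the two furans. The tetraene is assembled by two esterifications from a citronellal-derived 2-alkylacrylic acid carrying the methyl stereocentre, a monosilylated butenediol and a 3-furyl-substituted acrylic acid. The (E)-2-methylpropenoic acid is attached last by a Doebner condensation.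

Key step: step 21

Remark on the chemistry: the carbinol carbons made in step 1 and present in the butenediol are carried as epimer mixtures, since each ends as an sp2 furan carbon; only the methyl-bearing carbon is stereodefined and names give its descriptor alone.

Step 1
Reactants: 1 (S)-citronellal; 2 vinylmagnesium bromide
Product: 3 (5S)-5,9-dimethyldeca-1,8-dien-3-ol (both C3 epimers)
Conditions: CH2=CHMgBr (1.2 equiv), THF, −78 to 0 °C; then sat. aq. NH4Cl
Reagents that add atoms: none
Why: Grignard 1,2-addition of the vinyl nucleophile to the unhindered aldehyde is fast at low temperature; the new carbinol carbon forms without control as both epimers, which is harmless because it later becomes C2 of the central furan, and the methyl-bearing carbon is beta to the carbonyl and cannot epimerise.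

Step 2
Reactants: 3 (5S)-5,9-dimethyldeca-1,8-dien-3-ol
Product: 4 tert-butyl{[(5S)-5,9-dimethyldeca-1,8-dien-3-yl]oxy}dimethylsilane
Conditions: TBSCl, imidazole, DMF, rt
Reagents that add atoms: tert-butyldimethylsilyl chloride, CC(C)(C)[Si](C)(C)Cl
Why: Silyl ether formation with the silyl chloride and imidazole is standard for a secondary alcohol and masks the carbinol for the oxidative and basic steps that follow, without creating a stereocentre.

Step 3
Reactants: 4 tert-butyl{[(5S)-5,9-dimethyldeca-1,8-dien-3-yl]oxy}dimethylsilane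
Product: 5 tert-butyl{[(5S)-7-(3,3-dimethyloxiran-2-yl)-5-methylhept-1-en-3-yl]oxy}dimethylsilane (both epoxide epimers)
Conditions: mCPBA (1.05 equiv), CH2Cl2, 0 °C
Reagents that add atoms: 3-chloroperoxybenzoic acid, OOC(=O)c1cccc(Cl)c1
Why: Prilezhaev epoxidation follows alkene nucleophilicity, so the trisubstituted alkene should react far faster than the monosubstituted vinyl group, which is further deactivated by the allylic silyloxy group; the new epoxide carbon forms as both epimers and is destroyed in the next step.

Step 4
Reactants: 5 tert-butyl{[(5S)-7-(3,3-dimethyloxiran-2-yl)-5-methylhept-1-en-3-yl]oxy}dimethylsilane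
Product: 7 (4S)-6-{[tert-butyl(dimethyl)silyl]oxy}-4-methyloct-7-enal, via vicinal diol 6 (not isolated)
Conditions: H5IO6 (1.2 equiv), THF/Et2O, 0 °C
Reagents that add atoms: none
Why: Periodic acid hydrates the trisubstituted epoxide at its tertiary carbon and cleaves the resulting glycol at once (glycol cleavage), releasing acetone and the aldehyde, while the vinyl group and the secondary silyl ether should survive the short cold exposure.

Step 5
Reactants: 7 (4S)-6-{[tert-butyl(dimethyl)silyl]oxy}-4-methyloct-7-enal
Product: 8 (4S)-6-{[tert-butyl(dimethyl)silyl]oxy}-4-methyloct-7-en-1-ol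
Conditions: NaBH4, MeOH, 0 °C
Reagents that add atoms: none
Why: Borohydride reduction of the aldehyde is chemoselective, leaves the vinyl group and the silyl ether intact and creates no stereocentre.

Step 6
Reactants: 8 (4S)-6-{[tert-butyl(dimethyl)silyl]oxy}-4-methyloct-7-en-1-ol
Product: 9 tert-butyl{[(5S)-8-iodo-5-methyloct-1-en-3-yl]oxy}dimethylsilane
Conditions: PPh3, I2, imidazole, CH2Cl2, 0 °C to rt
Reagents that add atoms: iodine, II
Why: Appel-type iodination converts the primary alcohol to the iodide by SN2 displacement of an alkoxyphosphonium ion under buffered conditions that spare the silyl ether and the alkene.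

Step 7
Reactants: 9 tert-butyl{[(5S)-8-iodo-5-methyloct-1-en-3-yl]oxy}dimethylsilane; 10 triethyl phosphonoacetate
Product: 11 ethyl (6S)-8-{[tert-butyl(dimethyl)silyl]oxy}-2-(diethoxyphosphoryl)-6-methyldec-9-enoate (both C2 epimers)
Conditions: NaH, 10 (1.5 equiv), THF/DMF, 0 °C; then 9, 60 °C
Reagents that add atoms: none
Why: SN2 C-alkylation of the sodium phosphonoacetate enolate with an unhindered primary iodide should be clean when the anion is used in excess to suppress dialkylation; the new phosphonate-bearing carbon forms as both epimers and becomes sp2 in the next step.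

Step 8
Reactants: 11 ethyl (6S)-8-{[tert-butyl(dimethyl)silyl]oxy}-2-(diethoxyphosphoryl)-6-methyldec-9-enoate
Product: 12 ethyl (6S)-8-{[tert-butyl(dimethyl)silyl]oxy}-6-methyl-2-methylidenedec-9-enoate
Conditions: 37% aq. HCHO, K2CO3, THF, 65 °C
Reagents that add atoms: formaldehyde, C=O
Why: Horner–Wadsworth–Emmons methylenation of an alkylated phosphonoacetate with aqueous formaldehyde and carbonate is a standard route to 2-alkylacrylates, and the mild base leaves the silyl ether and the remote stereocentre alone.

Step 9
Reactants: 12 ethyl (6S)-8-{[tert-butyl(dimethyl)silyl]oxy}-6-methyl-2-methylidenedec-9-enoate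
Product: 13 (6S)-8-{[tert-butyl(dimethyl)silyl]oxy}-6-methyl-2-methylidenedec-9-enoic acid
Conditions: LiOH, THF/H2O, rt; then 1 M HCl to pH 4, 0 °C
Reagents that add atoms: lithium hydroxide, [Li+].[OH-]
Why: Saponification of the ethyl ester in aqueous THF without an alcohol cosolvent avoids conjugate addition of alkoxide to the acrylate, and acidification only to pH 4 in the cold keeps the silyl ether.

Step 10
Reactants: 14 but-3-ene-1,2-diol (racemic)
Product: 15 1-{[tert-butyl(diphenyl)silyl]oxy}but-3-en-2-ol (racemic)
Conditions: TBDPSCl (1.0 equiv), imidazole, CH2Cl2, −20 to 0 °C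
Reagents that add atoms: tert-butyl(chloro)diphenylsilane, CC(C)(C)[Si](Cl)(c1ccccc1)c1ccccc1
Why: Selective monosilylation of a 1,2-diol with the bulky silyl chloride should occur at the primary hydroxyl on steric grounds, leaving the secondary allylic hydroxyl free for esterification.

Step 11
Reactants: 13 (6S)-8-{[tert-butyl(dimethyl)silyl]oxy}-6-methyl-2-methylidenedec-9-enoic acid; 15 1-{[tert-butyl(diphenyl)silyl]oxy}but-3-en-2-ol
Product: 16 1-{[tert-butyl(diphenyl)silyl]oxy}but-3-en-2-yl (6S)-8-{[tert-butyl(dimethyl)silyl]oxy}-6-methyl-2-methylidenedec-9-enoate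
Conditions: DCC, DMAP (cat.), CH2Cl2, 0 °C to rt
Reagents that add atoms: none
Why: Steglich esterification (carbodiimide activation with DMAP acyl transfer) couples 2-alkylacrylic acids with secondary allylic alcohols under neutral conditions that touch neither silyl ether, and no stereocentre is formed.

Step 12
Reactants: 16 1-{[tert-butyl(diphenyl)silyl]oxy}but-3-en-2-yl (6S)-8-{[tert-butyl(dimethyl)silyl]oxy}-6-methyl-2-methylidenedec-9-enoate
Product: 17 1-{[tert-butyl(diphenyl)silyl]oxy}but-3-en-2-yl (6S)-8-hydroxy-6-methyl-2-methylidenedec-9-enoate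
Conditions: CSA (cat.), MeOH/CH2Cl2, 0 °C to rt
Reagents that add atoms: none
Why: Acid-catalysed methanolysis (selective desilylation) should remove the secondary tert-butyldimethylsilyl ether well before the far more acid-stable primary tert-butyldiphenylsilyl ether, and the acrylate ester is stable to catalytic acid at room temperature.

Step 13
Reactants: 18 3-furaldehyde; 10 triethyl phosphonoacetate
Product: 19 ethyl (2E)-3-(furan-3-yl)prop-2-enoate
Conditions: NaH, 10, THF, 0 °C; then 18, 0 °C to rt
Reagents that add atoms: none
Why: Horner–Wadsworth–Emmons olefination of an aromatic aldehyde with the stabilised phosphonate anion should give the (E)-enoate, the geometry being irrelevant after the next step.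

Step 14
Reactants: 19 ethyl (2E)-3-(furan-3-yl)prop-2-enoate
Product: 20 ethyl 3-(furan-3-yl)propanoate
Conditions: H2 (1 atm), 5% Pd/C, EtOAc, rt
Reagents that add atoms: none
Why: Catalytic hydrogenation of the conjugated disubstituted alkene at one atmosphere is much faster than reduction of the aromatic furan, so stopping after one equivalent of hydrogen should give the saturated ester.

Step 15
Reactants: 20 ethyl 3-(furan-3-yl)propanoate
Product: 21 3-(furan-3-yl)propan-1-ol
Conditions: LiAlH4, Et2O, 0 °C; then H2O
Reagents that add atoms: none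
Why: Hydride reduction of the ester with LiAlH4 gives the primary alcohol and does not affect the furan.

Step 16
Reactants: 21 3-(furan-3-yl)propan-1-ol
Product: 22 3-(3-iodopropyl)furan
Conditions: PPh3, I2, imidazole, CH2Cl2, 0 °C
Reagents that add atoms: iodine, II
Why: Appel-type iodination with the preformed phosphine–iodine adduct converts the primary alcohol to the iodide by SN2 displacement, and the buffered medium keeps free iodine and acid away from the furan.

Step 17
Reactants: 22 3-(3-iodopropyl)furan; 10 triethyl phosphonoacetate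
Product: 23 ethyl 2-(diethoxyphosphoryl)-5-(furan-3-yl)pentanoate (racemic)
Conditions: NaH, 10 (1.5 equiv), THF/DMF, 0 °C; then 22, 60 °C
Reagents that add atoms: none
Why: SN2 C-alkylation of the phosphonoacetate enolate with the primary iodide is the same reliable operation as in step 7, the excess anion suppressing dialkylation and the racemic alpha carbon becoming sp2 in the next step.

Step 18
Reactants: 23 ethyl 2-(diethoxyphosphoryl)-5-(furan-3-yl)pentanoate
Product: 24 ethyl 5-(furan-3-yl)-2-methylidenepentanoate
Conditions: 37% aq. HCHO, K2CO3, THF, 65 °C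
Reagents that add atoms: formaldehyde, C=O
Why: Horner–Wadsworth–Emmons methylenation with formaldehyde under carbonate conditions gives the 2-alkylacrylate, and the weakly basic medium is harmless to the furan.

Step 19
Reactants: 24 ethyl 5-(furan-3-yl)-2-methylidenepentanoate
Product: 25 5-(furan-3-yl)-2-methylidenepentanoic acid
Conditions: LiOH, THF/H2O, rt; then 1 M HCl to pH 4, 0 °C
Reagents that add atoms: lithium hydroxide, [Li+].[OH-]
Why: Saponification of the ethyl ester frees the acid, and the brief cold acidification to pH 4 should not harm the 3-alkylfuran.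

Step 20
Reactants: 17 1-{[tert-butyl(diphenyl)silyl]oxy}but-3-en-2-yl (6S)-8-hydroxy-6-methyl-2-methylidenedec-9-enoate; 25 5-(furan-3-yl)-2-methylidenepentanoic acid
Product: 26 1-{[tert-butyl(diphenyl)silyl]oxy}but-3-en-2-yl (6S)-8-{[5-(furan-3-yl)-2-methylidenepentanoyl]oxy}-6-methyl-2-methylidenedec-9-enoate (tetraene bis-acrylate)
Conditions: DCC, DMAP (cat.), CH2Cl2, 0 °C to rt
Reagents that add atoms: none
Why: A second Steglich esterification acylates the freed secondary allylic alcohol with the furyl-bearing 2-alkylacrylic acid and completes the tetraene, with no stereocentre formed and the primary silyl ether untouched.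

Step 21
Reactants: 26 tetraene bis-acrylate
Product: 29 bis-butenolide 5-{(2S)-5-[5-({[tert-butyl(diphenyl)silyl]oxy}methyl)-2-oxo-2,5-dihydrofuran-3-yl]-2-methylpentyl}-3-[3-(furan-3-yl)propyl]furan-2(5H)-one, via ring-A mono-butenolide 27 (not isolated), via ring-B mono-butenolide 28 (not isolated)
Conditions: second-generation Grubbs catalyst (H2IMes)(PCy3)Cl2Ru=CHPh (10 mol%, two portions), toluene (2 mM), 80 °C, argon sparge
Reagents that add atoms: none
Why: The ruthenium benzylidene should load at each monosubstituted vinyl group, the resulting alkylidene adds [2+2] to the 1,1-disubstituted acrylate alkene of the same ester unit, and cycloreversion of the ruthenacyclobutane releases the trisubstituted ring alkene while the methylidene left on ruthenium is lost as ethene in the next turnover. The closest known reaction type is the ring-closing metathesis of 2-alkylacrylates of secondary allylic alcohols to 3-alkyl-5-substituted furan-2(5H)-ones with second-generation ruthenium carbenes, applied here to two such units in one molecule. Ring A (later the acid-bearing furan) and ring B (later the central furan) each close as a five-membered unsaturated lactone by metathesis of a 1,6-diene tethered through its ester C(=O)–O link, the bond formed being the ring C=C that becomes C3–C4 of the furan. No stereocentre is created, the two lactone CH–O carbons are carried as epimer mixtures that vanish on aromatisation, and the (S)-methyl carbon is remote from both reacting sites. The step needs site selectivity, each vinyl group pairing with the acrylate of its own ester, and this is secured by the 1,6-spacing that makes five-membered closure far faster than the crossed pairings to an eight-membered carbocycle or to twelve- and fourteen-membered rings, with high dilution, heat to populate the reactive ester rotamer and purging of ethene holding back intermolecular metathesis. The 3-alkylfuran, the silyl ether and both ester links are not substrates for the catalyst.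

Step 22
Reactants: 29 bis-butenolide
Product: 31 tert-butyl{[4-((4S)-5-{4-[3-(furan-3-yl)propyl]furan-2-yl}-4-methylpentyl)furan-2-yl]methoxy}diphenylsilane, via bis-lactol 30 (not isolated)
Conditions: i-Bu2AlH (2.4 equiv), CH2Cl2, −78 °C; then 1 M aq. HCl, THF, 0 °C to rt
Reagents that add atoms: none
Why: Partial reduction of each lactone by i-Bu2AlH at low temperature stops at the aluminium lactolate, and on acidic work-up each 2-hydroxy-2,5-dihydrofuran loses water with aromatisation as the driving force to give the furan, the lactol and former carbinol stereocentres disappearing in the process.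

Step 23
Reactants: 31 tert-butyl{[4-((4S)-5-{4-[3-(furan-3-yl)propyl]furan-2-yl}-4-methylpentyl)furan-2-yl]methoxy}diphenylsilane
Product: 32 [4-((4S)-5-{4-[3-(furan-3-yl)propyl]furan-2-yl}-4-methylpentyl)furan-2-yl]methanol
Conditions: Bu4NF, THF, 0 °C to rt
Reagents that add atoms: none
Why: Fluoride-mediated desilylation cleaves the silicon–oxygen bond under basic conditions that the three acid-sensitive furans tolerate.

Step 24
Reactants: 32 [4-((4S)-5-{4-[3-(furan-3-yl)propyl]furan-2-yl}-4-methylpentyl)furan-2-yl]methanol
Product: 33 4-((4S)-5-{4-[3-(furan-3-yl)propyl]furan-2-yl}-4-methylpentyl)furan-2-carbaldehyde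
Conditions: activated MnO2 (excess), CH2Cl2, rt
Reagents that add atoms: none
Why: Activated MnO2 oxidises the furfuryl alcohol, a benzylic-type alcohol, to the aldehyde without over-oxidation and without attacking the furan rings.

Step 25
Reactants: 33 4-((4S)-5-{4-[3-(furan-3-yl)propyl]furan-2-yl}-4-methylpentyl)furan-2-carbaldehyde; 34 methylmalonic acid
Product: 36 (2E)-3-[4-((4S)-5-{4-[3-(furan-3-yl)propyl]furan-2-yl}-4-methylpentyl)furan-2-yl]-2-methylprop-2-enoic acid (target), via beta-hydroxy diacid 35 (not isolated)
Conditions: 34 (3 equiv), pyridine, piperidine (cat.), 90 °C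
Reagents that add atoms: none
Why: In this Knoevenagel–Doebner condensation the amine-catalysed aldol addition of methylmalonic acid to the aldehyde is followed by decarboxylative dehydration in hot pyridine, which should give the (E)-acid because the anti-periplanar loss of carbon dioxide and hydroxide places the furyl group trans to the remaining carboxyl group, the arrangement that is also the more stable one.

Compound list
1 | (S)-citronellal, (3S)-3,7-dimethyloct-6-enal | CC(C)=CCC[C@H](C)CC=O | starting material
2 | vinylmagnesium bromide | C=C[Mg]Br | starting material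
3 | (5S)-5,9-dimethyldeca-1,8-dien-3-ol, both C3 epimers | CC(C)=CCC[C@H](C)CC(O)C=C | intermediate
4 | tert-butyl{[(5S)-5,9-dimethyldeca-1,8-dien-3-yl]oxy}dimethylsilane | CC(C)=CCC[C@H](C)CC(O[Si](C)(C)C(C)(C)C)C=C | intermediate
5 | tert-butyl{[(5S)-7-(3,3-dimethyloxiran-2-yl)-5-methylhept-1-en-3-yl]oxy}dimethylsilane | CC1(C)OC1CC[C@H](C)CC(O[Si](C)(C)C(C)(C)C)C=C | intermediate
6 | (6S)-8-{[tert-butyl(dimethyl)silyl]oxy}-2,6-dimethyldec-9-ene-2,3-diol (vicinal diol, not isolated) | CC(C)(O)C(O)CC[C@H](C)CC(O[Si](C)(C)C(C)(C)C)C=C | intermediate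
7 | (4S)-6-{[tert-butyl(dimethyl)silyl]oxy}-4-methyloct-7-enal | O=CCC[C@H](C)CC(O[Si](C)(C)C(C)(C)C)C=C | intermediate
8 | (4S)-6-{[tert-butyl(dimethyl)silyl]oxy}-4-methyloct-7-en-1-ol | OCCC[C@H](C)CC(O[Si](C)(C)C(C)(C)C)C=C | intermediate
9 | tert-butyl{[(5S)-8-iodo-5-methyloct-1-en-3-yl]oxy}dimethylsilane | ICCC[C@H](C)CC(O[Si](C)(C)C(C)(C)C)C=C | intermediate
10 | triethyl phosphonoacetate | CCOC(=O)CP(=O)(OCC)OCC | starting material
11 | ethyl (6S)-8-{[tert-butyl(dimethyl)silyl]oxy}-2-(diethoxyphosphoryl)-6-methyldec-9-enoate | CCOC(=O)C(CCC[C@H](C)CC(O[Si](C)(C)C(C)(C)C)C=C)P(=O)(OCC)OCC | intermediate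
12 | ethyl (6S)-8-{[tert-butyl(dimethyl)silyl]oxy}-6-methyl-2-methylidenedec-9-enoate | C=C(CCC[C@H](C)CC(O[Si](C)(C)C(C)(C)C)C=C)C(=O)OCC | intermediate
13 | (6S)-8-{[tert-butyl(dimethyl)silyl]oxy}-6-methyl-2-methylidenedec-9-enoic acid | C=C(CCC[C@H](C)CC(O[Si](C)(C)C(C)(C)C)C=C)C(=O)O | intermediate
14 | but-3-ene-1,2-diol, racemic | C=CC(O)CO | starting material
15 | 1-{[tert-butyl(diphenyl)silyl]oxy}but-3-en-2-ol, racemic | C=CC(O)CO[Si](c1ccccc1)(c1ccccc1)C(C)(C)C | intermediate
16 | 1-{[tert-butyl(diphenyl)silyl]oxy}but-3-en-2-yl (6S)-8-{[tert-butyl(dimethyl)silyl]oxy}-6-methyl-2-methylidenedec-9-enoate | C=C(CCC[C@H](C)CC(O[Si](C)(C)C(C)(C)C)C=C)C(=O)OC(C=C)CO[Si](c1ccccc1)(c1ccccc1)C(C)(C)C | intermediate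
17 | 1-{[tert-butyl(diphenyl)silyl]oxy}but-3-en-2-yl (6S)-8-hydroxy-6-methyl-2-methylidenedec-9-enoate | C=C(CCC[C@H](C)CC(O)C=C)C(=O)OC(C=C)CO[Si](c1ccccc1)(c1ccccc1)C(C)(C)C | intermediate
18 | 3-furaldehyde, furan-3-carbaldehyde | O=Cc1ccoc1 | starting material
19 | ethyl (2E)-3-(furan-3-yl)prop-2-enoate | CCOC(=O)/C=C/c1ccoc1 | intermediate
20 | ethyl 3-(furan-3-yl)propanoate | CCOC(=O)CCc1ccoc1 | intermediate
21 | 3-(furan-3-yl)propan-1-ol | OCCCc1ccoc1 | intermediate
22 | 3-(3-iodopropyl)furan | ICCCc1ccoc1 | intermediate
23 | ethyl 2-(diethoxyphosphoryl)-5-(furan-3-yl)pentanoate, racemic | CCOC(=O)C(CCCc1ccoc1)P(=O)(OCC)OCC | intermediate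
24 | ethyl 5-(furan-3-yl)-2-methylidenepentanoate | C=C(CCCc1ccoc1)C(=O)OCC | intermediate
25 | 5-(furan-3-yl)-2-methylidenepentanoic acid | C=C(CCCc1ccoc1)C(=O)O | intermediate
26 | tetraene bis-acrylate, 1-{[tert-butyl(diphenyl)silyl]oxy}but-3-en-2-yl (6S)-8-{[5-(furan-3-yl)-2-methylidenepentanoyl]oxy}-6-methyl-2-methylidenedec-9-enoate | C=C(CCC[C@H](C)CC(OC(=O)C(=C)CCCc1ccoc1)C=C)C(=O)OC(C=C)CO[Si](c1ccccc1)(c1ccccc1)C(C)(C)C | intermediate
27 | ring-A mono-butenolide, (5S)-8-[5-({[tert-butyl(diphenyl)silyl]oxy}methyl)-2-oxo-2,5-dihydrofuran-3-yl]-5-methyloct-1-en-3-yl 5-(furan-3-yl)-2-methylidenepentanoate (not isolated) | O=C1OC(CO[Si](c2ccccc2)(c2ccccc2)C(C)(C)C)C=C1CCC[C@H](C)CC(OC(=O)C(=C)CCCc1ccoc1)C=C | intermediate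
28 | ring-B mono-butenolide, 1-{[tert-butyl(diphenyl)silyl]oxy}but-3-en-2-yl (6S)-7-{4-[3-(furan-3-yl)propyl]-5-oxo-2,5-dihydrofuran-2-yl}-6-methyl-2-methylideneheptanoate (not isolated) | C=C(CCC[C@H](C)CC1OC(=O)C(CCCc2ccoc2)=C1)C(=O)OC(C=C)CO[Si](c1ccccc1)(c1ccccc1)C(C)(C)C | intermediate
29 | bis-butenolide, 5-{(2S)-5-[5-({[tert-butyl(diphenyl)silyl]oxy}methyl)-2-oxo-2,5-dihydrofuran-3-yl]-2-methylpentyl}-3-[3-(furan-3-yl)propyl]furan-2(5H)-one | O=C1OC(CO[Si](c2ccccc2)(c2ccccc2)C(C)(C)C)C=C1CCC[C@H](C)CC1OC(=O)C(CCCc2ccoc2)=C1 | intermediate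
30 | bis-lactol, 5-{(2S)-5-[5-({[tert-butyl(diphenyl)silyl]oxy}methyl)-2-hydroxy-2,5-dihydrofuran-3-yl]-2-methylpentyl}-3-[3-(furan-3-yl)propyl]-2,5-dihydrofuran-2-ol (not isolated) | OC1OC(CO[Si](c2ccccc2)(c2ccccc2)C(C)(C)C)C=C1CCC[C@H](C)CC1OC(O)C(CCCc2ccoc2)=C1 | intermediate
31 | tert-butyl{[4-((4S)-5-{4-[3-(furan-3-yl)propyl]furan-2-yl}-4-methylpentyl)furan-2-yl]methoxy}diphenylsilane | CC(C)(C)[Si](OCc1cc(CCC[C@H](C)Cc2cc(CCCc3ccoc3)co2)co1)(c1ccccc1)c1ccccc1 | intermediate
32 | [4-((4S)-5-{4-[3-(furan-3-yl)propyl]furan-2-yl}-4-methylpentyl)furan-2-yl]methanol | OCc1cc(CCC[C@H](C)Cc2cc(CCCc3ccoc3)co2)co1 | intermediate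
33 | 4-((4S)-5-{4-[3-(furan-3-yl)propyl]furan-2-yl}-4-methylpentyl)furan-2-carbaldehyde | O=Cc1cc(CCC[C@H](C)Cc2cc(CCCc3ccoc3)co2)co1 | intermediate
34 | methylmalonic acid | CC(C(=O)O)C(=O)O | starting material
35 | beta-hydroxy diacid, 2-{hydroxy[4-((4S)-5-{4-[3-(furan-3-yl)propyl]furan-2-yl}-4-methylpentyl)furan-2-yl]methyl}-2-methylpropanedioic acid (not isolated) | CC(C(O)c1cc(CCC[C@H](C)Cc2cc(CCCc3ccoc3)co2)co1)(C(=O)O)C(=O)O | intermediate
36 | (2E)-3-[4-((4S)-5-{4-[3-(furan-3-yl)propyl]furan-2-yl}-4-methylpentyl)furan-2-yl]-2-methylprop-2-enoic acid, CNP0088458.1 | C/C(=C\c1cc(CCC[C@H](C)Cc2cc(CCCc3ccoc3)co2)co1)C(=O)O | target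

Total step count: 25.
Longest linear sequence: 17 steps (steps 1–9, 11, 12 and 20–25, from (S)-citronellal).

Steps most likely to fail

Step 21. One ester unit may close while the second stalls as the catalyst decays over the long hot reaction, or intermolecular cross-metathesis of the vinyl groups may compete and give oligomers. The fallback separates the two closures in time. It sets out from 16, which holds only one diene ester pair. A single ring-closing metathesis with the same ruthenium carbene should give the silyl-protected mono-butenolide F1. Acid-catalysed methanolysis of its secondary silyl ether, as in step 12, should give the hydroxy butenolide F2. Steglich esterification of F2 with acid 25 then delivers 27, where the route is rejoined; 27 needs only one further five-membered closure to reach 29.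

Step 22. Warming before the quench may let the aluminium lactolates collapse and over-reduce to ring-opened enediols, and the mineral acid used for dehydration may degrade the electron-rich furans or the furfuryl silyl ether. The fallback makes the over-reduction deliberate and avoids mineral acid. It sets out from 29. Excess i-Bu2AlH (CH2Cl2, −78 to 0 °C) should open both lactones to the bis-(Z)-enediol tetraol F3. Activated MnO2 (CH2Cl2, rt) then oxidises one allylic hydroxyl of each (Z)-ene-1,4-diol unit. The resulting gamma-hydroxy enal or enone closes to the lactol and loses water on silica or with a trace of pyridinium tosylate; either regiochemistry of oxidation gives the same furan. The route is rejoined at 31.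

Step 25. Addition of the hindered methylmalonic acid to the electron-rich furfural may be slow, so that thermal decarboxylation of the reagent or partial formation of the (Z)-acid competes. The fallback sets out from 33. Wittig olefination with the stabilised ylide ethyl 2-(triphenylphosphoranylidene)propanoate (toluene, 80 °C) should give the (E)-configured ethyl ester F4 under the usual selectivity of stabilised ylides. Saponification of F4 with LiOH in aqueous THF returns to the route at 36.

Further compounds
F1 | step 21 | 5-({[tert-butyl(diphenyl)silyl]oxy}methyl)-3-[(4S)-6-{[tert-butyl(dimethyl)silyl]oxy}-4-methyloct-7-enyl]furan-2(5H)-one | O=C1OC(CO[Si](c2ccccc2)(c2ccccc2)C(C)(C)C)C=C1CCC[C@H](C)CC(O[Si](C)(C)C(C)(C)C)C=C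
F2 | step 21 | 5-({[tert-butyl(diphenyl)silyl]oxy}methyl)-3-[(4S)-6-hydroxy-4-methyloct-7-enyl]furan-2(5H)-one | O=C1OC(CO[Si](c2ccccc2)(c2ccccc2)C(C)(C)C)C=C1CCC[C@H](C)CC(O)C=C
F3 | step 22 | bis-(Z)-enediol tetraol from ring-opening reduction of both lactones of 29 (each lactone C(=O)–O becomes CH2OH plus a free secondary OH, both trisubstituted alkenes Z, silyl ether and (S)-methyl carbon unchanged) | OC/C(CCC[C@H](C)CC(O)/C=C(\CO)CCCc1ccoc1)=C\C(O)CO[Si](c1ccccc1)(c1ccccc1)C(C)(C)C
F4 | step 25 | ethyl (2E)-3-[4-((4S)-5-{4-[3-(furan-3-yl)propyl]furan-2-yl}-4-methylpentyl)furan-2-yl]-2-methylprop-2-enoate | CCOC(=O)/C(C)=C/c1cc(CCC[C@H](C)Cc2cc(CCCc3ccoc3)co2)co1
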